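**Quick number.** You asked for one. Teal was to run warm until 20 h and cold after, so I reckoned blue and amber, the two ends, first and then joined them.

all flasks: left-handed substrate 0.53 M; right-handed substrate 0.53 M; partner 0.636 M
- Wednesday's: free catalyst 0.55 mM; added ligand 0.99 mM; temperature −35 °C; run made earlier
- Monday's: free catalyst 0.83 mM; added ligand 0.99 mM; temperature −24 °C; run made earlier
- Friday's: free catalyst 1.1 mM; added ligand 2 mM; temperature −35 °C; run made earlier
- teal: free catalyst 1.1 mM; added ligand 0.99 mM; at −20 °C until 20 h, from then on at −40 °C; time 30 h
- amber: free catalyst 1.1 mM; added ligand 0.99 mM; temperature −40 °C; time 30 h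
- blue: free catalyst 1.1 mM; added ligand 0.99 mM; temperature −20 °C; time 30 h

| run | time / h | left-handed product / % | right-handed product / % | left-handed substrate / % |
|---|---|---|---|---|
| Wednesday's | 3.00 | 5 | 0 | 42 |
| Wednesday's | 6.00 | 9 | 0 | 37 |
| Wednesday's | 15.0 | 19 | 5 | 29 |
| Wednesday's | 40.0 | 34 | 5 | 20 |
| Monday's | 2.50 | 16 | 3 | 32 |
| Monday's | 5.00 | 24 | 6 | 28 |
| Monday's | 12.0 | 29 | 7 | 21 |
| Monday's | 20.0 | 29 | 9 | 17 |
| Friday's | 10.0 | 25 | 5 | 29 |
| Friday's | 20.0 | 34 | 5 | 16 |
| Friday's | 25.0 | 35 | 5 | 17 |
| Friday's | 40.0 | 37 | 7 | 10 |

(each reading ± 1.5 percentage points)

- free catalyst is single-handed; left-handed substrate and right-handed substrate are mirror images of each other, charged as a racemate, each of them at the stated concentration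

- the flask that comes out highest in share of left-handed product in all that became left-handed product or right-handed product, or "all alike" when all lie within 1.5 percentage points (teal / amber / blue / all alike)
- share of left-handed product in all that became left-handed product or right-handed product, teal
- share of left-handed product in all that became left-handed product or right-handed product, amber
- share of left-handed product in all that became left-handed product or right-handed product, blue

**The factor.** I used the selectivity factor of this kinetic resolution: the logarithm of the fraction of left-handed substrate left, over the logarithm of the fraction of right-handed substrate left, the latter being its charge less the right-handed product. The last readings gave 8.70 on Wednesday's run and 10.7 on Friday's, averaging 9.68 at −35 °C, and 5.44 on Monday's at −24 °C. Keeping the same ratio per degree, I reached 12.6 at −40 °C and 4.41 at −20 °C, the warm selectivity factor, both carrying the scatter of the readings.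

**Two ends.** Monday's products gained 2 percentage points between 12.0 h and 20.0 h, with 34.0% of the left-handed substrate left, and Friday's run stood at 34.0% after 25.0 h, so I assumed that fraction for both blue and amber. Left-handed substrate used, over that plus the right-handed use implied by the factor, gave amber 88.9% and blue 75.2%.

**The join.** Monday's run had flattened by 20.0 h at −24 °C on 0.83 mM of free catalyst, so I expected teal, warmer on 1.1 mM, to be finished before cooling and put it at blue's 75.2%, not between.

**The forecast.** It named amber, with teal 76%, amber 88% and blue 75%, holding that “cooling changes almost nothing”; I too had amber first, but I had teal level with blue, whereas the forecast set teal higher than blue.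

**Result.** Amber came highest at 86.8%, with teal 73.4% and blue 73.4%.

    free catalyst + left-handed substrate ⇌ catalyst intermediate A (K = 1.70 /M, k = 7600 /M/h, Ea = 51.0 kJ/mol, ΔH = −27.0 kJ/mol)
    partner + catalyst intermediate B → free catalyst + right-handed product (k = 370 /M/h, Ea = 54.0 kJ/mol)
    partner + catalyst intermediate A → free catalyst + left-handed product (k = 780 /M/h, Ea = 50.0 kJ/mol)
    partner → decomposed reagent (k = 0.150 /h, Ea = 86.0 kJ/mol)
    free catalyst + right-handed substrate ⇌ catalyst intermediate B (K = 1.00 /M, k = 1400 /M/h, Ea = 49.0 kJ/mol, ΔH = −1.00 kJ/mol)
    free catalyst + added ligand ⇌ idle complex, settled at all times (K = 410 /M, ΔH = −25.0 kJ/mol)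
    (constants at −20 °C)

At the change, after 20.0 h, teal's [partner] stood at 0.0366% of its charge and its left-handed product, after the same 20.0 h, at 28.9%. After 30.0 h teal's left-handed product stood at 28.9%. With 4.41 and the 42% of left-handed substrate left in teal, the share comes to 76.5%. For teal's neighbour on 2.80 mM of free catalyst, with 29% left, it comes to 74.4%, where that flask gave 71.3%.

The data are calculated on assumed constants; noise was put on by code.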